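## Strategy

- The retrosynthesis cuts ring C at two bonds, O1–C8a and C4–C4a, giving 3,5-dimethoxybenzyne (ring A) and an (S)-3-aryl-3-silyloxypropanoate that carries ring B, O1, C2, C3 and C4.
- Enabling feature: C8a (bearing O1) and C4a (bearing the C4 carbonyl) are adjacent carbons of ring A and so correspond to an aryne triple bond. The C5 methoxy beside C4a sends an oxygen nucleophile to C8a and the carbanion to C4a, and O1–C2–C3–C4 is a β-oxy ester that offers the carbanion an acyl group within a six-membered closure.
- Forward: ring A is bought as 3,5-dimethoxyphenol and converted into an ortho-silylaryl triflate (steps 1–3). Ring B is bought as 3,4,5-trimethoxyacetophenone, which is carbomethoxylated, reduced and O-silylated (steps 4–6).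
- The dihydropyranone ring C is the only ring constructed and forms in the final step, which also unites the two fragments.
- Stereochemistry: C2, the single stereocentre, is set as the (S)-carbinol by ruthenium-catalysed asymmetric hydrogenation of the β-keto ester. It is carried into the target with retention, because the C2–O bond is never broken.

Key step: step 7

Remark on the chemistry: the target SMILES is read as (2S). The sense of induction in step 5 is assigned by analogy with aroylacetates; should the (R)-ligand deliver the (R)-carbinol, the ligand antipode would be used with nothing else changed.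

## Route

Step 1
Reactants: 1 3,5-dimethoxyphenol
Product: 2 2-bromo-3,5-dimethoxyphenol
Conditions: NBS (1.0 equiv), CH2Cl2, −78 °C to 0 °C
Reagents that add atoms: N-bromosuccinimide (NBS), O=C1CCC(=O)N1Br
Why: Electrophilic aromatic bromination in which every free position is activated by all three oxygen substituents, but the two equivalent positions ortho to the hydroxyl are statistically favoured and less hindered than C4 between the two methoxy groups, so one equivalent of NBS at low temperature should stop at the 2-bromide, any 4-bromo isomer being removed by chromatography.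

Step 2
Reactants: 2 2-bromo-3,5-dimethoxyphenol
Product: 3 (2-bromo-3,5-dimethoxyphenoxy)trimethylsilane
Conditions: HMDS (excess), THF, 70 °C; volatiles removed in vacuo
Reagents that add atoms: hexamethyldisilazane (HMDS), C[Si](C)(C)N[Si](C)(C)C
Why: O-Silylation of a phenol by HMDS with loss of ammonia is neutral and salt-free, leaves the aryl bromide untouched and should give an aryl silyl ether that can be lithiated after simple evaporation.

Step 3
Reactants: 3 (2-bromo-3,5-dimethoxyphenoxy)trimethylsilane
Product: 6 3,5-dimethoxy-2-(trimethylsilyl)phenyl trifluoromethanesulfonate, via (2-lithio-3,5-dimethoxyphenoxy)trimethylsilane 4 (not isolated), via lithium 3,5-dimethoxy-2-(trimethylsilyl)phenoxide 5 (not isolated)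
Conditions: n-BuLi (1.1 equiv), THF, −78 °C; then Tf2O (1.2 equiv), −78 °C to 0 °C
Reagents that add atoms: trifluoromethanesulfonic anhydride (Tf2O), O=S(=O)(OS(=O)(=O)C(F)(F)F)C(F)(F)F
Why: Bromine–lithium exchange gives aryllithium 4, whose anionic 1,3-shift of silicon from oxygen to carbon (retro-Brook rearrangement) is driven by formation of the more stable phenoxide 5, and O-triflation of 5 completes the standard passage from an ortho-bromophenol to an ortho-silylaryl triflate.

Step 4
Reactants: 7 3,4,5-trimethoxyacetophenone; 8 dimethyl carbonate (3 equiv)
Product: 9 methyl 3-oxo-3-(3,4,5-trimethoxyphenyl)propanoate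
Conditions: NaH (2.5 equiv), THF, reflux; then aq. HCl, 0 °C
Reagents that add atoms: none
Why: Crossed Claisen condensation in which the sodium enolate of the methyl ketone is acylated by the non-enolisable carbonate and the equilibrium is pulled forward by deprotonation of the β-keto ester, which is released on acidification.

Step 5
Reactants: 9 methyl 3-oxo-3-(3,4,5-trimethoxyphenyl)propanoate
Product: 10 methyl (S)-3-hydroxy-3-(3,4,5-trimethoxyphenyl)propanoate
Conditions: H2 (30 bar), [RuCl(p-cymene)((R)-SEGPHOS)]Cl (1 mol %), MeOH, 60 °C
Reagents that add atoms: none
Why: Noyori asymmetric hydrogenation of a β-keto ester, in which the substrate chelates ruthenium through its ketone and ester oxygens and hydride is delivered to the carbonyl face fixed by the atropisomeric diphosphine, the (R)-ligand being expected to give the (S)-carbinol at the future C2 (the facial sense that gives (R)-3-hydroxybutanoate, the descriptor differing only because aryl outranks CH2CO2Me), with methanol matching the methyl ester so that no transesterification can occur.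

Step 6
Reactants: 10 methyl (S)-3-hydroxy-3-(3,4,5-trimethoxyphenyl)propanoate
Product: 11 methyl (S)-3-(trimethylsilyloxy)-3-(3,4,5-trimethoxyphenyl)propanoate
Conditions: TMSCl (1.2 equiv), Et3N (1.5 equiv), CH2Cl2, 0 °C to rt; pentane, filtration through Celite
Reagents that add atoms: chlorotrimethylsilane (TMSCl), C[Si](C)(C)Cl
Why: Standard O-silylation of a secondary alcohol with a silyl chloride and an amine base touches no bond at the stereocentre, and the non-aqueous work-up should deliver the labile silyl ether free of hydroxylic protons, as the annulation requires.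

Step 7
Reactants: 6 3,5-dimethoxy-2-(trimethylsilyl)phenyl trifluoromethanesulfonate (1.5 equiv); 11 methyl (S)-3-(trimethylsilyloxy)-3-(3,4,5-trimethoxyphenyl)propanoate
Product: 15 (S)-5,7-dimethoxy-2-(3,4,5-trimethoxyphenyl)chroman-4-one, via 3,5-dimethoxybenzyne 12 (not isolated), via cesium alkoxide 13 (not isolated), via O-arylated aryl anion 14 (not isolated)
Conditions: CsF (3 equiv), 18-crown-6 (0.2 equiv), THF, 0 °C to rt; then AcOH, 0 °C
Reagents that add atoms: none
Why: Proposed new method: fluoride should remove the C-silyl group of 6, the ortho triflate departing to give 3,5-dimethoxybenzyne 12, and should also cleave the O–Si bond of 11 to unmask alkoxide 13; 13 adds to the aryne carbon that becomes C8a, and the resulting aryl anion 14 at the future C4a attacks the methyl ester and expels methoxide to give the ketone. The nearest precedents are xanthone formation from arynes and methyl salicylates (phenoxide arylation, then acyl capture by the aryl anion) and aryne insertion into the amide N–C(O) bond of azetidin-2-ones, which gives 2,3-dihydroquinolin-4(1H)-ones; an aliphatic β-silyloxy ester has not been shown to react in this way. Ring C closes by formation of O1–C8a followed by a 6-exo-trig acylation that forms C4–C4a. No stereocentre is created: C2 arrives in 11, only its O–Si bond is broken, and since oxygen still outranks aryl, CH2 and H at C2 the centre is S in the product as in 11. The step needs regioselective addition to the unsymmetrical aryne, which the methoxy beside the triple bond secures by distorting the aryne and by stabilising negative charge at C4a inductively (the remote methoxy opposes this only weakly), and it needs acyl capture to outrun proton transfer from C3–H to the aryl anion, which the absence of any O–H proton, the aprotic medium and the short tether to a reactive methyl ester should favour. The substoichiometric crown ether keeps soluble fluoride, and hence free alkoxide, low against retro-aldol cleavage, and the acetic acid quench neutralises methoxide before it can open the flavanone by retro-oxa-Michael reaction and racemise C2.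

## Compound list

1 | 3,5-dimethoxyphenol | COc1cc(O)cc(OC)c1 | starting material
2 | 2-bromo-3,5-dimethoxyphenol | COc1cc(O)c(Br)c(OC)c1 | intermediate
3 | (2-bromo-3,5-dimethoxyphenoxy)trimethylsilane | COc1cc(O[Si](C)(C)C)c(Br)c(OC)c1 | intermediate
4 | (2-lithio-3,5-dimethoxyphenoxy)trimethylsilane | COc1cc(O[Si](C)(C)C)c([Li])c(OC)c1 | intermediate
5 | lithium 3,5-dimethoxy-2-(trimethylsilyl)phenoxide | [Li+].COc1cc([O-])c([Si](C)(C)C)c(OC)c1 | intermediate
6 | 3,5-dimethoxy-2-(trimethylsilyl)phenyl trifluoromethanesulfonate | COc1cc(OC)c([Si](C)(C)C)c(OS(=O)(=O)C(F)(F)F)c1 | intermediate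
7 | 3,4,5-trimethoxyacetophenone | CC(=O)c1cc(OC)c(OC)c(OC)c1 | starting material
8 | dimethyl carbonate | COC(=O)OC | starting material
9 | methyl 3-oxo-3-(3,4,5-trimethoxyphenyl)propanoate | COC(=O)CC(=O)c1cc(OC)c(OC)c(OC)c1 | intermediate
10 | methyl (S)-3-hydroxy-3-(3,4,5-trimethoxyphenyl)propanoate | O[C@H](c1cc(OC)c(OC)c(OC)c1)CC(=O)OC | intermediate
11 | methyl (S)-3-(trimethylsilyloxy)-3-(3,4,5-trimethoxyphenyl)propanoate | C[Si](C)(C)O[C@H](c1cc(OC)c(OC)c(OC)c1)CC(=O)OC | intermediate
12 | 3,5-dimethoxybenzyne (1,2-didehydro-3,5-dimethoxybenzene) | COC1=CC(OC)=CC#C1 | intermediate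
13 | cesium (S)-3-methoxy-3-oxo-1-(3,4,5-trimethoxyphenyl)propan-1-olate | [Cs+].[O-][C@H](c1cc(OC)c(OC)c(OC)c1)CC(=O)OC | intermediate
14 | cesium 2,4-dimethoxy-6-{[(S)-3-methoxy-3-oxo-1-(3,4,5-trimethoxyphenyl)propyl]oxy}benzen-1-ide | [Cs+].COc1cc(OC)[c-]c(O[C@H](c2cc(OC)c(OC)c(OC)c2)CC(=O)OC)c1 | intermediate
15 | (S)-5,7-dimethoxy-2-(3,4,5-trimethoxyphenyl)chroman-4-one | COc1cc(OC)c2c(c1)O[C@H](c1cc(OC)c(OC)c(OC)c1)CC2=O | target

## Step count and risks

Total steps: 7. Longest linear sequence: 4 steps (1 → 2 → 3 → 6 → 15, or equally 7 → 9 → 10 → 11 → 15).

**Step 7 (the proposed annulation).** Three processes could defeat it. The aryl anion may take a proton from C3–H instead of attacking the ester, which would be followed by β-elimination of the aryloxide. The unmasked alkoxide may fragment by retro-aldol cleavage before it meets the aryne. The product may open and reclose under base (retro-oxa-Michael, then oxa-Michael), which would erode the enantiopurity at C2.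

The fallback uses known chemistry only; it sets out from keto ester 9 and phenol 1 and returns to the route at target 15. Because a Mitsunobu etherification inverts the carbinol, the enantiomeric alcohol is needed. Keto ester 9 would be hydrogenated as in step 5 but with [RuCl(p-cymene)((S)-SEGPHOS)]Cl, to give methyl (R)-3-hydroxy-3-(3,4,5-trimethoxyphenyl)propanoate F1. Mitsunobu reaction of F1 with phenol 1 (PPh3, DIAD, toluene, 0 °C to rt) should proceed with inversion to methyl (S)-3-(3,5-dimethoxyphenoxy)-3-(3,4,5-trimethoxyphenyl)propanoate F2. The 3,4,5-trimethoxyphenyl group is close to electronically neutral, so ionisation at the benzylic carbon should not compete. Mild saponification (LiOH, THF/H2O, 0 °C, then HCl to pH 3) would give (S)-3-(3,5-dimethoxyphenoxy)-3-(3,4,5-trimethoxyphenyl)propanoic acid F3. Intramolecular Friedel–Crafts acylation through the mixed trifluoroacetic anhydride (TFAA, CH2Cl2, 0 °C) would then close ring C onto one of the two equivalent positions ortho to the ether oxygen and deliver 15.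

**Step 1 (bromination).** Competing attack at C4 between the two methoxy groups, and a second bromination, could give a mixture that is hard to separate.

The fallback sets out from phenol 1 and returns to the route at silyl triflate 6, replacing steps 1 to 3 by a directed ortho-metalation. Phenol 1 would be carbamoylated (isopropyl isocyanate, cat. Et3N, CH2Cl2, rt) to 3,5-dimethoxyphenyl N-isopropylcarbamate F4. Carbamate-directed ortho-lithiation (TBSOTf, TMEDA, Et2O; then n-BuLi, −78 °C) and a TMSCl quench, with the temporary N-silyl group lost on acidic work-up, should place silicon between the carbamate and a methoxy group. This gives 3,5-dimethoxy-2-(trimethylsilyl)phenyl N-isopropylcarbamate F5. Cleavage of the carbamate (DBU, Et2NH, MeCN, 40 °C) and triflation of the phenoxide in the same flask with PhNTf2 would give 6.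

**Step 5 (asymmetric hydrogenation).** Enantiofacial discrimination in hydride delivery to the aryl ketone may be incomplete, since aroylacetates are less well-behaved than alkyl β-keto esters.

The fallback replaces catalyst control by a resolution; it sets out from keto ester 9 and returns to the route at hydroxy ester 10. Reduction of 9 with NaBH4 (MeOH, 0 °C) would give racemic methyl 3-hydroxy-3-(3,4,5-trimethoxyphenyl)propanoate F6. Lipase-mediated acylation (Burkholderia cepacia lipase, vinyl acetate, t-BuOMe, 30 °C) should, by the usual enantiopreference of lipases for secondary alcohols with one large and one medium substituent, acetylate the (R)-enantiomer. This would give methyl (R)-3-acetoxy-3-(3,4,5-trimethoxyphenyl)propanoate F7 and leave (S)-alcohol 10, which is separated by chromatography.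

## Further compounds

F1 | step 7 | methyl (R)-3-hydroxy-3-(3,4,5-trimethoxyphenyl)propanoate | O[C@@H](c1cc(OC)c(OC)c(OC)c1)CC(=O)OC
F2 | step 7 | methyl (S)-3-(3,5-dimethoxyphenoxy)-3-(3,4,5-trimethoxyphenyl)propanoate | COc1cc(OC)cc(O[C@H](c2cc(OC)c(OC)c(OC)c2)CC(=O)OC)c1
F3 | step 7 | (S)-3-(3,5-dimethoxyphenoxy)-3-(3,4,5-trimethoxyphenyl)propanoic acid | COc1cc(OC)cc(O[C@H](c2cc(OC)c(OC)c(OC)c2)CC(=O)O)c1
F4 | step 1 | 3,5-dimethoxyphenyl N-isopropylcarbamate | COc1cc(OC)cc(OC(=O)NC(C)C)c1
F5 | step 1 | 3,5-dimethoxy-2-(trimethylsilyl)phenyl N-isopropylcarbamate | COc1cc(OC)c([Si](C)(C)C)c(OC(=O)NC(C)C)c1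
F6 | step 5 | racemic methyl 3-hydroxy-3-(3,4,5-trimethoxyphenyl)propanoate | OC(c1cc(OC)c(OC)c(OC)c1)CC(=O)OC
F7 | step 5 | methyl (R)-3-acetoxy-3-(3,4,5-trimethoxyphenyl)propanoate | CC(=O)O[C@@H](c1cc(OC)c(OC)c(OC)c1)CC(=O)OC
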